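In a one-step world, where Z meets X in excess and gives J, J at a given time is a fixed share of the Z charged. The percent readings then match from flask to flask, and J in mM grows in step with the charge. That is the zero of the scale, and the earlier flasks test it.

| flask | Z | X | remark | time |
|---|---|---|---|---|
| elm | 18 mM | 60 mM | run made earlier |  |
| maple | 120 mM | 60 mM | run made earlier |  |
| Wednesday's | 20 mM | 60.0 mM |  | 1.5 h |
| Friday's | 40 mM | 60.0 mM |  | 1.5 h |
| Monday's | 80 mM | 60.0 mM |  | 1.5 h |
| Tuesday's | 150 mM | 60.0 mM |  | 1.5 h |

- elm (time / min: J / %): 12.0: 3.0; 25.0: 5.5; 40.0: 6.7; 50.0: 7.3; 60.0: 7.3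
- maple (time / min: J / %): 12.0: 1.2; 25.0: 1.1; 40.0: 1.6; 50.0: 1.1; 60.0: 1.2

(readings scatter by 0.5 percentage points)

1. [J] at the end for Wednesday's, Friday's, Monday's, Tuesday's, in this order
2. how the row runs (rises, then falls / rises all the way / falls all the way / falls, then rises / hardly changes)

Elm levels off at 7.3% of 18 mM, which is 1.31 mM of J. Maple stays flat at a mean of 1.24% of 120 mM, which is 1.49 mM. Elm's share carried over to maple asks for 8.76 mM, so maple holds far less J than the one-step world allows.

These two flasks are two independent readings of J in mM, at different charges of Z. They part by 0.180 mM, less than the scatter of maple's mean, 0.268 mM, so the two readings agree within their scatter. Elm's scatter is 0.0900 mM.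

The comparison gives 0.0656, give or take 0.102. This is the apparent order in the charge: the logarithm of the ratio of J in mM between two flasks, over the logarithm of the ratio of their Z charges. The one-step world has order one; these flasks read close to zero. But two ends fix a straight line on the logarithmic scale, and a hump between them passes unseen.

Carried from elm, this order gives 1.32 mM for Wednesday's and 1.51 mM for Tuesday's, a row that rises all the way. The forecast differs: 1.34 mM, 1.43 mM, 1.45 mM, 1.42 mM, a row that rises, then falls, with J “falling slightly at high Z as X is consumed”.

The flasks give 1.47 mM, 1.90 mM, 1.75 mM and 1.30 mM; the row rises, then falls.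

    G + X ⇌ E + J (K = 1.90, k = 0.00500 /M/s)
    G → L (k = 0.00230 /s)
    Z + X ⇌ E + G (K = 0.390, k = 0.0130 /M/s)

From Wednesday's to Tuesday's the order is −0.0610, against the 0.0656 of the earlier ends. Inside that span, Wednesday's to Friday's carries 0.370, and Monday's to Tuesday's −0.473. In Friday's, J stood at 4.75% of the Z charged from 0.750 h to 1.50 h, while the step from Z and X to E and G took Z from 32.8% to 17.6% and L reached 75.8%. In Tuesday's, X fell from 10.4% to 2.79% of its charge over the same interval, while J slid from 1.25% to 0.869% of the Z charged.

(The numbers in the tables come from a simulation with made-up constants.)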